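**Retrosynthetic overview**

Rings: A = 4-hydroxyphenyl of the styryl group; B = benzo ring of the styryl-bearing dihydrobenzofuran (O1, C2, C3, styryl on C4); F = 4-hydroxyphenyl on C2; C = benzo ring of the second dihydrobenzofuran (O1', C2', C3'); D = 3,5-dihydroxyphenyl on C3'; E = 4-hydroxyphenyl on C2'.
The strategy rests on the C2–C3 bond of the ring B dihydrobenzofuran: C2 is a benzylic ether carbon (O1 and ring F) and C3 sits on ring B ortho to O1, so a carbene at C3 and a benzylic C–H of a 4-methoxybenzyl (PMB) ether on O1 stand in a 1,5 relationship.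
Disconnections, backwards: the Z alkene at C4 (Suzuki–Miyaura on the C4 chloride, after the methyl ethers have been exchanged for silyl ethers, so the alkene never meets BBr3); the C3–ring C bond (nickel/photoredox decarboxylative arylation of the C3 acid with the 5-bromide of fragment 2, trans to ring F); the C2–C3 bond (rhodium carbene C–H insertion).
Fragment 2 (rings C, D, E) comes from 5-bromo-2-hydroxy-3-methoxybenzaldehyde by the diaryl-carbene version of the same insertion (C2'–C3'), followed by acid epimerisation of C2' to the trans ring.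
Order of ring formation: furan ring on ring B (step 6), furan ring on ring C (step 12), union of the two halves (step 14), Z-styryl group (step 18).

Key step: step 6

Assumption: in this reaction class the S-configured N-phthaloyl amino-carboxylate dirhodium catalysts are taken to give the (2R) ring carbon, and both insertions here need (2S), so the R-configured catalysts Rh2(R-PTTL)4 (from D-tert-leucine) and Rh2(R-PTAD)4 are used; if either sense proves opposite, the mirror-image catalyst is used and nothing else changes.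

**Route**

Step 1
Reactants: 1 1-chloro-3,5-dimethoxybenzene; 2 methyl chlorooxoacetate
Product: 3 methyl 2-(2-chloro-4,6-dimethoxyphenyl)-2-oxoacetate
Conditions: AlCl3 (1.2 equiv), CH2Cl2, −10 → 0 °C
Reagents that add atoms: none
Why: Friedel–Crafts acylation, in which the acylium ion attacks the position para to one methoxy group and ortho to the other (next to chlorine), the usual site for 5-substituted 1,3-dimethoxybenzenes, so the 1,2,3,5 pattern of ring B is fixed and the ketone later directs step 2 and supplies the diazo carbon.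

Step 2
Reactants: 3 methyl 2-(2-chloro-4,6-dimethoxyphenyl)-2-oxoacetate
Product: 4 methyl 2-(2-chloro-6-hydroxy-4-methoxyphenyl)-2-oxoacetate
Conditions: BCl3 (2.2 equiv), CH2Cl2, −78 → 0 °C; aqueous work-up
Reagents that add atoms: none
Why: Chelation-controlled ether cleavage, in which BCl3 bridges the ketone oxygen and the ortho methoxy oxygen in a six-membered chelate and chloride removes only that methyl group, while the para methoxy group and the methyl ester are not activated at this temperature.

Step 3
Reactants: 4 methyl 2-(2-chloro-6-hydroxy-4-methoxyphenyl)-2-oxoacetate; 5 4-methoxybenzyl chloride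
Product: 6 methyl 2-[2-chloro-4-methoxy-6-(4-methoxybenzyloxy)phenyl]-2-oxoacetate
Conditions: K2CO3, DMF, 40 °C
Reagents that add atoms: none
Why: Williamson ether synthesis on the phenoxide, which puts the 4-methoxybenzyl group (the future C2 and ring F) on the oxygen that becomes O1, and the mild base leaves the keto ester intact.

Step 4
Reactants: 6 methyl 2-[2-chloro-4-methoxy-6-(4-methoxybenzyloxy)phenyl]-2-oxoacetate
Product: 7 methyl 2-[2-chloro-4-methoxy-6-(4-methoxybenzyloxy)phenyl]-2-(tosylhydrazinylidene)acetate (E/Z mixture)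
Conditions: TsNHNH2, MeOH, 60 °C
Reagents that add atoms: p-toluenesulfonyl hydrazide, Cc1ccc(cc1)S(=O)(=O)NN
Why: Hydrazone condensation at the ketone carbonyl of the α-keto ester, the more electrophilic carbonyl, which reacts without added acid so that the 4-methoxybenzyl ether survives.

Step 5
Reactants: 7 the tosylhydrazone
Product: 8 methyl 2-diazo-2-[2-chloro-4-methoxy-6-(4-methoxybenzyloxy)phenyl]acetate
Conditions: DBU, CH2Cl2, 0 °C → rt
Reagents that add atoms: none
Why: Bamford–Stevens elimination, in which DBU removes the N–H proton and sulfinate leaves, giving the ester-stabilised aryldiazoacetate without the need for an enolate of a hindered arylacetate.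

Step 6
Reactants: 8 methyl 2-diazo-2-[2-chloro-4-methoxy-6-(4-methoxybenzyloxy)phenyl]acetate
Product: 9 methyl (2S,3R)-4-chloro-6-methoxy-2-(4-methoxyphenyl)-2,3-dihydrobenzofuran-3-carboxylate (cis)
Conditions: Rh2(R-PTTL)4 (2 mol%; PTTL = N-phthaloyl-tert-leucinate), toluene (0.02 M), −60 → −40 °C
Reagents that add atoms: none
Why: Rh2(R-PTTL)4 takes nitrogen from 8 and gives a rhodium-bound donor/acceptor carbene at the future C3, which inserts into one benzylic C–H bond of the 4-methoxybenzyl ether through a three-centre, hydride-transfer-like transition state and so forms C2–C3. The closest known reaction type is the dirhodium carboxylate-catalysed intramolecular C–H insertion of aryldiazoacetates into ortho benzylic ethers, which gives cis-2-aryl-2,3-dihydrobenzofuran-3-carboxylates. The furan ring closes in the 1,5 mode (carbene carbon, C3a, C7a, O1, benzylic carbon), and the five-membered ring is favoured because the ether oxygen and the 4-methoxyphenyl group both activate that C–H bond. C2 is set by the chiral carboxylate ligands, which select one of the two enantiotopic benzylic hydrogens, and C3 comes out cis to ring F from the same transition state, a configuration that is not needed later. The step needs insertion to win over carbene dimerisation, attack on the aromatic ring of the benzyl group and reaction at the methoxy groups; the ortho ether holds the activated CH2 next to the carbene and low temperature and dilution help, but the chlorine and the ether that flank the carbene make it crowded, which is the main risk.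

Step 7
Reactants: 9 the cis ester
Product: 10 (2S,3R)-4-chloro-6-methoxy-2-(4-methoxyphenyl)-2,3-dihydrobenzofuran-3-carboxylic acid
Conditions: LiOH, THF/MeOH/H2O, 0 °C → rt; then 1 M HCl
Reagents that add atoms: lithium hydroxide (hydroxide oxygen), [Li+].[OH-]
Why: Ester saponification, in which partial epimerisation at C3 would be harmless because C3 becomes a planar radical in step 14, while C2 carries no acidic hydrogen and keeps its configuration.

Step 8
Reactants: 11 5-bromo-2-hydroxy-3-methoxybenzaldehyde; 5 4-methoxybenzyl chloride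
Product: 12 5-bromo-3-methoxy-2-(4-methoxybenzyloxy)benzaldehyde
Conditions: K2CO3, DMF, 50 °C
Reagents that add atoms: none
Why: Williamson ether synthesis, which places the future C2' and ring E on the oxygen that becomes O1' of fragment 2.

Step 9
Reactants: 12 the aldehyde; 13 3,5-dimethoxyphenylmagnesium bromide
Product: 14 [5-bromo-3-methoxy-2-(4-methoxybenzyloxy)phenyl](3,5-dimethoxyphenyl)methanol (racemic)
Conditions: THF, −78 → 0 °C; aqueous NH4Cl
Reagents that add atoms: none
Why: Grignard addition to the aldehyde at low temperature, where the aryl bromide does not exchange, and the racemic carbinol centre is removed in step 10.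

Step 10
Reactants: 14 the diaryl carbinol
Product: 15 [5-bromo-3-methoxy-2-(4-methoxybenzyloxy)phenyl](3,5-dimethoxyphenyl)methanone
Conditions: MnO2, CH2Cl2, rt
Reagents that add atoms: none
Why: MnO2 oxidation of a doubly benzylic alcohol to the diaryl ketone, a selective reaction that leaves the benzyl ether and the bromide alone.

Step 11
Reactants: 15 the diaryl ketone
Product: 16 the hydrazone of 15, [5-bromo-3-methoxy-2-(4-methoxybenzyloxy)phenyl](3,5-dimethoxyphenyl)methanone hydrazone (E/Z mixture)
Conditions: N2H4·H2O (excess), AcOH (cat.), EtOH, 80 °C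
Reagents that add atoms: hydrazine hydrate, NN.O
Why: Hydrazone condensation of a diaryl ketone, driven by excess hydrazine, which also suppresses azine formation.

Step 12
Reactants: 16 the hydrazone
Product: 18 (2S,3R)-5-bromo-3-(3,5-dimethoxyphenyl)-7-methoxy-2-(4-methoxyphenyl)-2,3-dihydrobenzofuran (cis), via diaryldiazomethane 17 (not isolated)
Conditions: MnO2, CH2Cl2, 0 °C; filter; Rh2(R-PTAD)4 (1 mol%; PTAD = (1-adamantyl)(N-phthalimido)acetate), CH2Cl2, −20 °C → rt
Reagents that add atoms: none
Why: Oxidation of the hydrazone to the diaryldiazomethane and dirhodium-catalysed intramolecular 1,5 C–H insertion of the donor/donor carbene into the 4-methoxybenzyl ether should close the furan ring of fragment 2 with the two aryl groups cis, the chiral catalyst selecting one enantiotopic benzylic hydrogen and so setting C3 as R (and C2 as S), while the aryl bromide is inert to the carbene.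

Step 13
Reactants: 18 the cis dihydrobenzofuran
Product: 19 (2R,3R)-5-bromo-3-(3,5-dimethoxyphenyl)-7-methoxy-2-(4-methoxyphenyl)-2,3-dihydrobenzofuran (trans; fragment 2)
Conditions: TFA (20 equiv), CH2Cl2 (0.01 M), 0 °C, short reaction time
Reagents that add atoms: none
Why: Acid-mediated epimerisation of a 2-aryl-2,3-dihydrobenzofuran, in which reversible ionisation of the C2–O bond gives a 4-methoxybenzyl cation that the phenol oxygen recaptures anti to the C3 aryl group, so C2 is inverted to R under control of the untouched C3 and the more stable trans ring results.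

Step 14
Reactants: 10 the C3 carboxylic acid; 19 the bromide of fragment 2
Product: 20 (2S,3S)-4-chloro-3-[(2R,3R)-3-(3,5-dimethoxyphenyl)-7-methoxy-2-(4-methoxyphenyl)-2,3-dihydrobenzofuran-5-yl]-6-methoxy-2-(4-methoxyphenyl)-2,3-dihydrobenzofuran
Conditions: NiCl2(dme) (10 mol%), 4,4'-di-tert-butyl-2,2'-bipyridine (15 mol%), Ir[dF(CF3)ppy]2(dtbbpy)PF6 (2 mol%), Cs2CO3, DMF, blue LEDs, rt
Reagents that add atoms: none
Why: Nickel/photoredox decarboxylative arylation, in which the excited iridium photocatalyst oxidises the caesium carboxylate, CO2 is lost, the planar benzylic C3 radical is taken up by the aryl–nickel species formed from 19 and zerovalent nickel, and reductive elimination forms the C3–ring C bond on the face anti to ring F, which sets C3 as S (trans) whatever the C3 configuration of 10, while the hindered, electron-rich C4–Cl bond is much slower in oxidative addition than the C–Br bond.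

Step 15
Reactants: 20 the hexamethyl ether
Product: 21 (2S,3S)-4-chloro-3-[(2R,3R)-3-(3,5-dihydroxyphenyl)-7-hydroxy-2-(4-hydroxyphenyl)-2,3-dihydrobenzofuran-5-yl]-2-(4-hydroxyphenyl)-2,3-dihydrobenzofuran-6-ol
Conditions: BBr3 (excess), CH2Cl2, −78 → 0 °C; MeOH, then aqueous NaHCO3
Reagents that add atoms: none
Why: Lewis acid cleavage of the six aryl methyl ethers with BBr3, carried out before any alkene is present, and any ionisation of a C2–O bond would be reversible and reclose to the trans rings, which are the more stable ones and are those required.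

Step 16
Reactants: 21 the hexaphenol
Product: 22 the hexakis(tert-butyldimethylsilyl) ether of 21
Conditions: TBSCl (9 equiv), imidazole, DMF, rt
Reagents that add atoms: tert-butyldimethylsilyl chloride, CC(C)(C)[Si](C)(C)Cl
Why: Silylation of the six phenols, so that the coupling in step 18 meets no free phenoxide and the last deprotection needs only fluoride.

Step 17
Reactants: 23 tert-butyl(4-ethynylphenoxy)dimethylsilane
Product: 24 (Z)-tert-butyldimethyl{4-[2-(4,4,5,5-tetramethyl-1,3,2-dioxaborolan-2-yl)ethenyl]phenoxy}silane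
Conditions: pinacolborane, [Rh(cod)Cl]2 (1.5 mol%), P(i-Pr)3 (6 mol%), Et3N, cyclohexane, rt
Reagents that add atoms: pinacolborane, [H]B1OC(C)(C)C(C)(C)O1
Why: Rhodium-catalysed trans-hydroboration of a terminal alkyne, which runs through a rhodium vinylidene and places boron and the aryl group cis, giving the Z alkenylboronate.

Step 18
Reactants: 22 the hexasilylated aryl chloride; 24 the Z alkenylboronate
Product: 25 the heptakis(tert-butyldimethylsilyl) ether of the target, with the Z-styryl group on C4
Conditions: Pd(OAc)2 (5 mol%), SPhos (10 mol%), K3PO4, toluene/H2O, 80 °C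
Reagents that add atoms: none
Why: Suzuki–Miyaura coupling, in which the electron-rich biaryl phosphine allows oxidative addition into the hindered C4–Cl bond, transmetalation and reductive elimination keep the Z geometry, and any silyl ether lost to the base does not matter because step 19 removes all of them.

Step 19
Reactants: 25 the heptasilyl ether
Product: 26 the target, (2S,3S)-3-[(2R,3R)-3-(3,5-dihydroxyphenyl)-7-hydroxy-2-(4-hydroxyphenyl)-2,3-dihydrobenzofuran-5-yl]-2-(4-hydroxyphenyl)-4-[(Z)-2-(4-hydroxyphenyl)ethenyl]-2,3-dihydrobenzofuran-6-ol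
Conditions: TBAF, AcOH, THF, 0 °C; aqueous NH4Cl
Reagents that add atoms: none
Why: Fluoride cleavage of the seven aryl silyl ethers under acetic acid buffering, conditions that touch neither the Z alkene nor the benzylic ether bonds of the two dihydrobenzofurans and leave the four stereocentres as they are.

**Compound list**

1 | 1-chloro-3,5-dimethoxybenzene | COc1cc(Cl)cc(OC)c1 | starting material
2 | methyl chlorooxoacetate | COC(=O)C(=O)Cl | starting material
3 | methyl 2-(2-chloro-4,6-dimethoxyphenyl)-2-oxoacetate | COC(=O)C(=O)c1c(Cl)cc(OC)cc1OC | intermediate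
4 | methyl 2-(2-chloro-6-hydroxy-4-methoxyphenyl)-2-oxoacetate | COC(=O)C(=O)c1c(Cl)cc(OC)cc1O | intermediate
5 | 4-methoxybenzyl chloride | COc1ccc(CCl)cc1 | starting material
6 | methyl 2-[2-chloro-4-methoxy-6-(4-methoxybenzyloxy)phenyl]-2-oxoacetate | COC(=O)C(=O)c1c(Cl)cc(OC)cc1OCc1ccc(OC)cc1 | intermediate
7 | tosylhydrazone of 6 (E/Z mixture) | COC(=O)C(=NNS(=O)(=O)c1ccc(C)cc1)c1c(Cl)cc(OC)cc1OCc1ccc(OC)cc1 | intermediate
8 | methyl 2-diazo-2-[2-chloro-4-methoxy-6-(4-methoxybenzyloxy)phenyl]acetate | COC(=O)C(=[N+]=[N-])c1c(Cl)cc(OC)cc1OCc1ccc(OC)cc1 | intermediate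
9 | methyl (2S,3R)-4-chloro-6-methoxy-2-(4-methoxyphenyl)-2,3-dihydrobenzofuran-3-carboxylate (cis) | COC(=O)[C@@H]1c2c(Cl)cc(OC)cc2O[C@@H]1c1ccc(OC)cc1 | intermediate
10 | (2S,3R)-4-chloro-6-methoxy-2-(4-methoxyphenyl)-2,3-dihydrobenzofuran-3-carboxylic acid | OC(=O)[C@@H]1c2c(Cl)cc(OC)cc2O[C@@H]1c1ccc(OC)cc1 | intermediate
11 | 5-bromo-2-hydroxy-3-methoxybenzaldehyde | COc1cc(Br)cc(C=O)c1O | starting material
12 | 5-bromo-3-methoxy-2-(4-methoxybenzyloxy)benzaldehyde | COc1ccc(COc2c(OC)cc(Br)cc2C=O)cc1 | intermediate
13 | 3,5-dimethoxyphenylmagnesium bromide (THF solution) | COc1cc(OC)cc([Mg]Br)c1 | starting material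
14 | [5-bromo-3-methoxy-2-(4-methoxybenzyloxy)phenyl](3,5-dimethoxyphenyl)methanol (racemic) | COc1ccc(COc2c(OC)cc(Br)cc2C(O)c2cc(OC)cc(OC)c2)cc1 | intermediate
15 | [5-bromo-3-methoxy-2-(4-methoxybenzyloxy)phenyl](3,5-dimethoxyphenyl)methanone | COc1ccc(COc2c(OC)cc(Br)cc2C(=O)c2cc(OC)cc(OC)c2)cc1 | intermediate
16 | hydrazone of 15 (E/Z mixture) | COc1ccc(COc2c(OC)cc(Br)cc2C(=NN)c2cc(OC)cc(OC)c2)cc1 | intermediate
17 | 5-bromo-1-[diazo(3,5-dimethoxyphenyl)methyl]-3-methoxy-2-(4-methoxybenzyloxy)benzene | COc1ccc(COc2c(OC)cc(Br)cc2C(=[N+]=[N-])c2cc(OC)cc(OC)c2)cc1 | intermediate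
18 | (2S,3R)-5-bromo-3-(3,5-dimethoxyphenyl)-7-methoxy-2-(4-methoxyphenyl)-2,3-dihydrobenzofuran (cis) | Brc1cc(OC)c2c(c1)[C@@H](c1cc(OC)cc(OC)c1)[C@@H](c1ccc(OC)cc1)O2 | intermediate
19 | (2R,3R)-5-bromo-3-(3,5-dimethoxyphenyl)-7-methoxy-2-(4-methoxyphenyl)-2,3-dihydrobenzofuran (trans) | Brc1cc(OC)c2c(c1)[C@@H](c1cc(OC)cc(OC)c1)[C@H](c1ccc(OC)cc1)O2 | intermediate
20 | (2S,3S)-4-chloro-3-[(2R,3R)-3-(3,5-dimethoxyphenyl)-7-methoxy-2-(4-methoxyphenyl)-2,3-dihydrobenzofuran-5-yl]-6-methoxy-2-(4-methoxyphenyl)-2,3-dihydrobenzofuran | Clc1cc(OC)cc2c1[C@H](c1cc(OC)c3c(c1)[C@@H](c1cc(OC)cc(OC)c1)[C@H](c1ccc(OC)cc1)O3)[C@@H](c1ccc(OC)cc1)O2 | intermediate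
21 | (2S,3S)-4-chloro-3-[(2R,3R)-3-(3,5-dihydroxyphenyl)-7-hydroxy-2-(4-hydroxyphenyl)-2,3-dihydrobenzofuran-5-yl]-2-(4-hydroxyphenyl)-2,3-dihydrobenzofuran-6-ol | Clc1cc(O)cc2c1[C@H](c1cc(O)c3c(c1)[C@@H](c1cc(O)cc(O)c1)[C@H](c1ccc(O)cc1)O3)[C@@H](c1ccc(O)cc1)O2 | intermediate
22 | hexakis(tert-butyldimethylsilyl) ether of 21 | Clc1cc(O[Si](C)(C)C(C)(C)C)cc2c1[C@H](c1cc(O[Si](C)(C)C(C)(C)C)c3c(c1)[C@@H](c1cc(O[Si](C)(C)C(C)(C)C)cc(O[Si](C)(C)C(C)(C)C)c1)[C@H](c1ccc(O[Si](C)(C)C(C)(C)C)cc1)O3)[C@@H](c1ccc(O[Si](C)(C)C(C)(C)C)cc1)O2 | intermediate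
23 | tert-butyl(4-ethynylphenoxy)dimethylsilane | C#Cc1ccc(O[Si](C)(C)C(C)(C)C)cc1 | starting material
24 | (Z)-tert-butyldimethyl{4-[2-(4,4,5,5-tetramethyl-1,3,2-dioxaborolan-2-yl)ethenyl]phenoxy}silane | CC(C)(C)[Si](C)(C)Oc1ccc(/C=C\B2OC(C)(C)C(C)(C)O2)cc1 | intermediate
25 | heptakis(tert-butyldimethylsilyl) ether of the target | CC(C)(C)[Si](C)(C)Oc1ccc(/C=C\c2cc(O[Si](C)(C)C(C)(C)C)cc3c2[C@H](c2cc(O[Si](C)(C)C(C)(C)C)c4c(c2)[C@@H](c2cc(O[Si](C)(C)C(C)(C)C)cc(O[Si](C)(C)C(C)(C)C)c2)[C@H](c2ccc(O[Si](C)(C)C(C)(C)C)cc2)O4)[C@@H](c2ccc(O[Si](C)(C)C(C)(C)C)cc2)O3)cc1 | intermediate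
26 | (2S,3S)-3-[(2R,3R)-3-(3,5-dihydroxyphenyl)-7-hydroxy-2-(4-hydroxyphenyl)-2,3-dihydrobenzofuran-5-yl]-2-(4-hydroxyphenyl)-4-[(Z)-2-(4-hydroxyphenyl)ethenyl]-2,3-dihydrobenzofuran-6-ol | Oc1ccc(/C=C\c2cc(O)cc3c2[C@H](c2cc(O)c4c(c2)[C@@H](c2cc(O)cc(O)c2)[C@H](c2ccc(O)cc2)O4)[C@@H](c2ccc(O)cc2)O3)cc1 | target

**Step count**

Total: 19 steps. Longest linear sequence: 12 steps (steps 1–7, 14, 15, 16, 18, 19).

**Steps most likely to fail, with fallbacks**

Step 6. The carbene carbon is flanked by chlorine and by the benzyloxy group, so the enantiotopic benzylic hydrogens may be poorly discriminated in the crowded pocket of the bulky chiral carboxylate catalyst, and turnover may be slow enough for carbene dimerisation to compete. The fallback gives up catalyst control and takes the configuration of C2 from a classical resolution. It sets out from 8: insertion with the open, robust achiral catalyst Rh2(esp)2 (CH2Cl2, rt, slow addition) would give the racemic cis ester F1. Saponification (LiOH, THF/MeOH/H2O) would give the racemic acid F2. Crystallisation with 1-phenylethylamine (whichever enantiomer gives the less soluble salt of the wanted acid) would give the diastereomerically pure ammonium salt F3, and acidification returns to the route at 10.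

Step 14. The C3 radical is hindered and easily oxidised, so it may be over-oxidised and lose the C2 hydrogen to give the aromatic benzofuran, or it may simply be reduced (protodecarboxylation) before the nickel centre captures it. The fallback generates the same radical by reduction instead of oxidation and uses a nucleophilic aryl partner. It sets out from 10 and 19: 10 with N-hydroxyphthalimide, N,N'-diisopropylcarbodiimide and DMAP (CH2Cl2, rt) would give the N-(acyloxy)phthalimide redox-active ester F4. Separately, 19 with n-BuLi (THF, −78 °C) and then ZnCl2 would give the arylzinc chloride F5. A thermal nickel-catalysed decarboxylative Negishi-type coupling of the two (NiCl2(dme), 4,4'-di-tert-butyl-2,2'-bipyridine, THF/DMF, rt) should again join C3 to ring C anti to ring F, returning to the route at 20.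

Step 18. Oxidative addition into the hindered, electron-rich C4–Cl bond may be slow, so protodeboronation of the alkenylboronate or Z to E erosion through reversible palladium hydride addition could overtake the coupling. The fallback builds the alkene geometry by reduction of an alkyne. It sets out from 22 and the alkyne 23: a copper-free Sonogashira coupling of the aryl chloride (PdCl2(MeCN)2, XPhos, Cs2CO3, MeCN, 90 °C) would give the diarylalkyne F6. Semihydrogenation over the Lindlar catalyst (Pd on CaCO3 poisoned with Pb(OAc)2, quinoline, H2, EtOAc) adds hydrogen syn and should give the Z alkene, returning to the route at 25.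

**Further compounds**

F1 | step 6 | methyl cis-4-chloro-6-methoxy-2-(4-methoxyphenyl)-2,3-dihydrobenzofuran-3-carboxylate (racemic) | COC(=O)C1c2c(Cl)cc(OC)cc2OC1c1ccc(OC)cc1
F2 | step 6 | cis-4-chloro-6-methoxy-2-(4-methoxyphenyl)-2,3-dihydrobenzofuran-3-carboxylic acid (racemic) | OC(=O)C1c2c(Cl)cc(OC)cc2OC1c1ccc(OC)cc1
F3 | step 6 | 1-phenylethylammonium (2S,3R)-4-chloro-6-methoxy-2-(4-methoxyphenyl)-2,3-dihydrobenzofuran-3-carboxylate (single diastereomer; cation drawn without its configuration) | CC([NH3+])c1ccccc1.[O-]C(=O)[C@@H]1c2c(Cl)cc(OC)cc2O[C@@H]1c1ccc(OC)cc1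
F4 | step 14 | 1,3-dioxoisoindolin-2-yl (2S,3R)-4-chloro-6-methoxy-2-(4-methoxyphenyl)-2,3-dihydrobenzofuran-3-carboxylate | O=C1c2ccccc2C(=O)N1OC(=O)[C@@H]1c2c(Cl)cc(OC)cc2O[C@@H]1c1ccc(OC)cc1
F5 | step 14 | [(2R,3R)-3-(3,5-dimethoxyphenyl)-7-methoxy-2-(4-methoxyphenyl)-2,3-dihydrobenzofuran-5-yl]zinc chloride | Cl[Zn]c1cc(OC)c2c(c1)[C@@H](c1cc(OC)cc(OC)c1)[C@H](c1ccc(OC)cc1)O2
F6 | step 18 | heptakis(tert-butyldimethylsilyl) ether of the C4 (4-hydroxyphenyl)ethynyl analogue of the target | CC(C)(C)[Si](C)(C)Oc1ccc(C#Cc2cc(O[Si](C)(C)C(C)(C)C)cc3c2[C@H](c2cc(O[Si](C)(C)C(C)(C)C)c4c(c2)[C@@H](c2cc(O[Si](C)(C)C(C)(C)C)cc(O[Si](C)(C)C(C)(C)C)c2)[C@H](c2ccc(O[Si](C)(C)C(C)(C)C)cc2)O4)[C@@H](c2ccc(O[Si](C)(C)C(C)(C)C)cc2)O3)cc1
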